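The route is built on disconnecting O1–C2 of the dihydrofuran ring A (furo[3,2-c]pyran-4-one numbering). Because O1 sits on C7a as the enol oxygen of the ring B pyran-2,4-dione and C2 is a benzylic carbon, ring A can be traced back to a three-membered ring spiro-fused at C3a. Catalytic iodide opens the C3a–C2 bond of that cyclopropane and the C7a oxygen recloses on C2 (Cloke–Wilson rearrangement), so one operation forms ring A and hands the cis geometry on as (2R,3S) through two inversions. The precursor is the penta-acetylated cis-1-aryl-2-pyronyl spirocyclopropane of a 6-arylpyran-2,4-dione, made by asymmetric carbene transfer from a 3-diazopyrandione to a Z-styrylpyrone.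

Key step: step 12

Remark: the S-configured dirhodium catalyst is assumed to select the alkene face that gives the (1R,2R) cyclopropane; if the sense proves opposite, its mirror-image catalyst Rh2(R-NTTL)4 is taken.

Remark: the spiro carbon C3 of cyclopropane 17 is stereogenic, is not controlled in step 11 and becomes the trigonal C3a in step 12, so 17 is drawn and named as its (3S) form and either configuration at that carbon would be carried through in the same way.

Step 1
Reactants: 1 malonyl dichloride (two molecules)
Product: 4 6-chloro-4-hydroxy-2H-pyran-2-one, via pyrone acid chloride 2 (not isolated), via pyrone carboxylic acid 3 (not isolated)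
Conditions: neat, rt, 3 d (HCl vented); then H2O, 1,4-dioxane, 50 °C
Reagents that add atoms: malonyl dichloride O=C(Cl)CC(=O)Cl (the second molecule of 1)
Why: Malonyl dichloride self-condenses (C-acylation of one molecule by another, then ring closure through an acid chloride enol oxygen) to the 3-chlorocarbonyl pyrone, and hydrolysis gives a vinylogous β-keto acid that should decarboxylate on warming, taking the oxygen of the water with it, while the C6–Cl bond stays in place.

Step 2
Reactants: 4 6-chloro-4-hydroxy-2H-pyran-2-one
Product: 5 6-chloro-2-oxo-2H-pyran-4-yl acetate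
Conditions: AcCl, i-Pr2NEt, CH2Cl2, −20 °C
Reagents that add atoms: acetyl chloride CC(=O)Cl
Why: O-acylation of the acidic pyronol (a vinylogous carboxylic acid) by an acid chloride in the presence of a hindered, non-nucleophilic amine at low temperature should give the enol acetate without substitution at C6 or O-to-C acyl migration.

Step 3
Reactants: 6 3,4-dihydroxybenzaldehyde
Product: 7 4-ethynylbenzene-1,2-diol
Conditions: dimethyl (1-diazo-2-oxopropyl)phosphonate, K2CO3 (excess), degassed MeOH, rt, argon; then aq. NH4Cl
Reagents that add atoms: dimethyl (1-diazo-2-oxopropyl)phosphonate CC(=O)C(=[N+]=[N-])P(=O)(OC)OC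
Why: Seyferth–Gilbert homologation in its Ohira–Bestmann form, in which methanolysis of the reagent releases the diazomethylphosphonate anion that adds to the aldehyde and, after phosphate elimination, loss of N2 and a 1,2-hydride shift, gives the terminal alkyne; excess carbonate allows for the two phenols and exclusion of air protects the catecholate.

Step 4
Reactants: 7 4-ethynylbenzene-1,2-diol
Product: 8 4-ethynyl-1,2-phenylene diacetate
Conditions: Ac2O, pyridine, CH2Cl2, 0 °C to rt
Reagents that add atoms: acetic anhydride CC(=O)OC(C)=O
Why: Pyridine-promoted acylation of both phenols is routine and installs the electron-withdrawing acetates that the key step needs on this ring.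

Step 5
Reactants: 5 6-chloro-2-oxo-2H-pyran-4-yl acetate, 8 4-ethynyl-1,2-phenylene diacetate
Product: 9 4-[(4-acetoxy-2-oxo-2H-pyran-6-yl)ethynyl]-1,2-phenylene diacetate
Conditions: PdCl2(PPh3)2 (3 mol %), CuI (5 mol %), i-Pr2NEt, THF, rt, degassed
Reagents that add atoms: none
Why: Sonogashira coupling, in which the C6–Cl bond of the 2-pyrone behaves as a vinylogous acyl chloride and adds readily to zerovalent palladium, the copper acetylide of 8 transmetallates, and the hindered amine should leave the three acetates alone.

Step 6
Reactants: 9 4-[(4-acetoxy-2-oxo-2H-pyran-6-yl)ethynyl]-1,2-phenylene diacetate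
Product: 10 4-[(Z)-2-(4-acetoxy-2-oxo-2H-pyran-6-yl)ethenyl]-1,2-phenylene diacetate
Conditions: H2 (1 atm), Pd/CaCO3 poisoned with Pb(OAc)2, quinoline, EtOAc, rt, dark
Reagents that add atoms: none
Why: Lindlar semihydrogenation delivers both hydrogen atoms to one face of the alkyne on the poisoned palladium surface, which fixes the Z geometry, while quinoline and measured hydrogen uptake should stop the reaction at the alkene; light is excluded because styrylpyrones isomerise photochemically.

Step 7
Reactants: 11 3,4-dihydroxyacetophenone
Product: 12 4-acetyl-1,2-phenylene diacetate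
Conditions: Ac2O, pyridine, CH2Cl2, 0 °C to rt
Reagents that add atoms: acetic anhydride CC(=O)OC(C)=O
Why: Standard acylation of the two phenols, done first so that ring B can be built under base-free conditions and no other catechol protecting group is needed.

Step 8
Reactants: 12 4-acetyl-1,2-phenylene diacetate
Product: 13 4-[1-(trimethylsilyloxy)ethenyl]-1,2-phenylene diacetate
Conditions: TMSOTf (1.05 equiv), Et3N, CH2Cl2, 0 °C
Reagents that add atoms: trimethylsilyl trifluoromethanesulfonate C[Si](C)(C)OS(=O)(=O)C(F)(F)F
Why: Soft enolisation (silyl triflate with a tertiary amine) should convert the aryl methyl ketone into its silyl enol ether much faster than it enolises the aryl acetates, so one equivalent is selective.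

Step 9
Reactants: 13 4-[1-(trimethylsilyloxy)ethenyl]-1,2-phenylene diacetate, 1 malonyl dichloride
Product: 15 4-(4-hydroxy-2-oxo-2H-pyran-6-yl)-1,2-phenylene diacetate, via dioxopentanoyl chloride 14 (not isolated)
Conditions: Et2O, −78 °C to rt
Reagents that add atoms: none
Why: Pyrone annulation of a silyl enol ether with malonyl dichloride, in which C-acylation at the enol ether terminus with loss of Me3SiCl gives the 3,5-dioxo acid chloride and the enol of its aryl ketone then closes onto the remaining acid chloride to give the 4-hydroxy-2-pyrone; no base is present, so the acetates should survive.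

Step 10
Reactants: 15 4-(4-hydroxy-2-oxo-2H-pyran-6-yl)-1,2-phenylene diacetate
Product: 16 4-(3-diazo-2,4-dioxo-3,4-dihydro-2H-pyran-6-yl)-1,2-phenylene diacetate
Conditions: 4-acetamidobenzenesulfonyl azide, Et3N, MeCN, 0 °C
Reagents that add atoms: 4-acetamidobenzenesulfonyl azide CC(=O)Nc1ccc(cc1)S(=O)(=O)N=[N+]=[N-]
Why: Regitz diazo transfer, in which the triethylammonium pyronolate attacks the terminal nitrogen of the sulfonyl azide through C3 and the adduct fragments to the sulfonamide and the 3-diazo-2,4-dione; triethylamine in acetonitrile should not cleave aryl acetates.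

Step 11
Reactants: 10 4-[(Z)-2-(4-acetoxy-2-oxo-2H-pyran-6-yl)ethenyl]-1,2-phenylene diacetate, 16 4-(3-diazo-2,4-dioxo-3,4-dihydro-2H-pyran-6-yl)-1,2-phenylene diacetate
Product: 17 (1R,2R,3S)-2-(4-acetoxy-2-oxo-2H-pyran-6-yl)-1,6-bis(3,4-diacetoxyphenyl)-5-oxaspiro[2.5]oct-6-ene-4,8-dione (aryl on C1 cis to pyronyl on C2)
Conditions: Rh2(S-NTTL)4 (2 mol %; NTTL = N-(1,8-naphthaloyl)-(S)-tert-leucinate), PhCF3, 40 °C, 16 (1.5 equiv) added over 6 h, dark
Reagents that add atoms: none
Why: The dirhodium tetracarboxylate decomposes the diazo dione to an electrophilic acceptor/acceptor carbene that adds to the alkene in one concerted, asynchronous step (metal-carbene cyclopropanation), so the Z geometry is copied into the cis C1/C2 relation, the chiral carboxylate ligands select the alkene face and so set C1 and C2 as (R,R), the acetylated arene should keep the product from ionising on the Lewis-acidic catalyst, and the spiro centre C3 is neither controlled nor needed.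

Step 12
Reactants: 17 (1R,2R,3S)-2-(4-acetoxy-2-oxo-2H-pyran-6-yl)-1,6-bis(3,4-diacetoxyphenyl)-5-oxaspiro[2.5]oct-6-ene-4,8-dione
Product: 19 (2R,3S)-3-(4-acetoxy-2-oxo-2H-pyran-6-yl)-2,6-bis(3,4-diacetoxyphenyl)-2,3-dihydro-4H-furo[3,2-c]pyran-4-one (cis penta-acetate), via ring-opened benzylic iodide 18 (not isolated)
Conditions: Bu4NI (15 mol %), MeCN, 45 °C, dark, argon
Reagents that add atoms: none
Why: Iodide attacks the benzylic carbon (C1 of 17, the future C2) of this donor–acceptor cyclopropane in an SN2 step that cleaves the bond to the spiro carbon (the future C3a–C2 bond) with inversion and releases the delocalised pyronolate 18, whose C7a oxygen then displaces iodide from C2 in a 5-exo-tet closure with a second inversion, forming O1–C2 and ring A and returning the catalyst. The closest known reaction type is the nucleophile-catalysed Cloke–Wilson rearrangement of spirocyclopropyl 1,3-dicarbonyl compounds to fused dihydrofurans. C2 is re-formed with net retention by the double inversion and C3 is never touched, so the cis relation written into the cyclopropane by the Z-alkene should appear as (2R,3S), while the spiro carbon becomes the trigonal C3a and its configuration in 17 therefore does not matter. Opening at the aryl-bearing carbon and not at the pyronyl-bearing one is secured by the arene, which stabilises the substitution transition state, against the electron-poor acetoxypyronyl group. Closure through the C7a (ketone-derived) oxygen and not through the C4 lactone oxygen is favoured because it gives the aromatic 2-pyrone of ring B. The acetylated catechol keeps the opening bimolecular by disfavouring a benzylic cation and the low iodide loading limits iodide-for-iodide exchange at C2, these being the two ways in which trans product could arise, and iodide is preferred to an amine catalyst because it cannot be acylated by the enol acetate of ring C or by the spiro enol lactone.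

Step 13
Reactants: 19 (2R,3S)-3-(4-acetoxy-2-oxo-2H-pyran-6-yl)-2,6-bis(3,4-diacetoxyphenyl)-2,3-dihydro-4H-furo[3,2-c]pyran-4-one
Product: 20 (2R,3S)-2,6-bis(3,4-dihydroxyphenyl)-3-(4-hydroxy-2-oxo-2H-pyran-6-yl)-2,3-dihydro-4H-furo[3,2-c]pyran-4-one (CNP0224684.1)
Conditions: NH4OAc (excess), degassed MeOH/H2O (4:1), rt, argon; then aq. citric acid to pH 3
Reagents that add atoms: none
Why: Ammonium acetate-mediated methanolysis (transesterification) should cleave the four aryl acetates and the more reactive enol acetate near neutrality, so neither a phenoxide that could expel O1 from C2 through a quinone methide nor a strong acid that could ionise C2–O1 is present, and the cis (2R,3S) configuration is kept.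

Compound list
1 | malonyl dichloride | O=C(Cl)CC(=O)Cl | starting material
2 | 6-chloro-4-hydroxy-2-oxo-2H-pyran-3-carbonyl chloride | O=C(Cl)c1c(O)cc(Cl)oc1=O | intermediate
3 | 6-chloro-4-hydroxy-2-oxo-2H-pyran-3-carboxylic acid | O=C(O)c1c(O)cc(Cl)oc1=O | intermediate
4 | 6-chloro-4-hydroxy-2H-pyran-2-one | O=c1cc(O)cc(Cl)o1 | intermediate
5 | 6-chloro-2-oxo-2H-pyran-4-yl acetate | CC(=O)Oc1cc(Cl)oc(=O)c1 | intermediate
6 | 3,4-dihydroxybenzaldehyde | O=Cc1ccc(O)c(O)c1 | starting material
7 | 4-ethynylbenzene-1,2-diol | C#Cc1ccc(O)c(O)c1 | intermediate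
8 | 4-ethynyl-1,2-phenylene diacetate | C#Cc1ccc(OC(C)=O)c(OC(C)=O)c1 | intermediate
9 | 4-[(4-acetoxy-2-oxo-2H-pyran-6-yl)ethynyl]-1,2-phenylene diacetate | CC(=O)Oc1cc(C#Cc2ccc(OC(C)=O)c(OC(C)=O)c2)oc(=O)c1 | intermediate
10 | 4-[(Z)-2-(4-acetoxy-2-oxo-2H-pyran-6-yl)ethenyl]-1,2-phenylene diacetate | CC(=O)Oc1cc(/C=C\c2ccc(OC(C)=O)c(OC(C)=O)c2)oc(=O)c1 | intermediate
11 | 3,4-dihydroxyacetophenone | CC(=O)c1ccc(O)c(O)c1 | starting material
12 | 4-acetyl-1,2-phenylene diacetate | CC(=O)c1ccc(OC(C)=O)c(OC(C)=O)c1 | intermediate
13 | 4-[1-(trimethylsilyloxy)ethenyl]-1,2-phenylene diacetate | C=C(O[Si](C)(C)C)c1ccc(OC(C)=O)c(OC(C)=O)c1 | intermediate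
14 | 5-(3,4-diacetoxyphenyl)-3,5-dioxopentanoyl chloride | O=C(Cl)CC(=O)CC(=O)c1ccc(OC(C)=O)c(OC(C)=O)c1 | intermediate
15 | 4-(4-hydroxy-2-oxo-2H-pyran-6-yl)-1,2-phenylene diacetate | O=c1cc(O)cc(-c2ccc(OC(C)=O)c(OC(C)=O)c2)o1 | intermediate
16 | 4-(3-diazo-2,4-dioxo-3,4-dihydro-2H-pyran-6-yl)-1,2-phenylene diacetate | [N-]=[N+]=C1C(=O)C=C(c2ccc(OC(C)=O)c(OC(C)=O)c2)OC1=O | intermediate
17 | (1R,2R,3S)-2-(4-acetoxy-2-oxo-2H-pyran-6-yl)-1,6-bis(3,4-diacetoxyphenyl)-5-oxaspiro[2.5]oct-6-ene-4,8-dione (cis) | O=c1cc(OC(C)=O)cc([C@H]2[C@]3(C(=O)C=C(c4ccc(OC(C)=O)c(OC(C)=O)c4)OC3=O)[C@H]2c2ccc(OC(C)=O)c(OC(C)=O)c2)o1 | intermediate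
18 | tetrabutylammonium 3-[(1R,2S)-1-(4-acetoxy-2-oxo-2H-pyran-6-yl)-2-(3,4-diacetoxyphenyl)-2-iodoethyl]-6-(3,4-diacetoxyphenyl)-2-oxo-2H-pyran-4-olate (ring-opened benzylic iodide, C2 inverted) | O=c1cc(OC(C)=O)cc([C@H]([C@H](I)c2ccc(OC(C)=O)c(OC(C)=O)c2)c2c([O-])cc(-c3ccc(OC(C)=O)c(OC(C)=O)c3)oc2=O)o1.CCCC[N+](CCCC)(CCCC)CCCC | intermediate
19 | (2R,3S)-3-(4-acetoxy-2-oxo-2H-pyran-6-yl)-2,6-bis(3,4-diacetoxyphenyl)-2,3-dihydro-4H-furo[3,2-c]pyran-4-one (cis penta-acetate) | O=c1cc(OC(C)=O)cc([C@H]2c3c(cc(-c4ccc(OC(C)=O)c(OC(C)=O)c4)oc3=O)O[C@H]2c2ccc(OC(C)=O)c(OC(C)=O)c2)o1 | intermediate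
20 | (2R,3S)-2,6-bis(3,4-dihydroxyphenyl)-3-(4-hydroxy-2-oxo-2H-pyran-6-yl)-2,3-dihydro-4H-furo[3,2-c]pyran-4-one (cis) | O=c1cc(O)cc([C@H]2c3c(cc(-c4ccc(O)c(O)c4)oc3=O)O[C@H]2c2ccc(O)c(O)c2)o1 | target

Total step count: 13.
Longest linear sequence: 7 steps (for example steps 7, 8, 9, 10, 11, 12 and 13; the branches that start with steps 1, 2 or with steps 3, 4 and run on through steps 5 and 6 are equally long).

Steps most likely to fail

Step 11. The chiral catalyst may discriminate poorly between the two faces of this electron-poor, Z-1,2-disubstituted alkene, so that carbene transfer proceeds but with low enantiomeric excess. The fallback gives up catalyst control in favour of resolution. Setting out from 10 and 16, the carbene transfer is run with the achiral, robust Rh2(esp)2 (esp = α,α,α′,α′-tetramethyl-1,3-benzenedipropanoate) under otherwise similar slow-addition conditions. This should give the racemic cis cyclopropane, that is 17 together with the (1S,2S,3R) enantiomer of 17 F1. Preparative chromatography on an immobilised polysaccharide chiral phase, with a non-alcoholic eluent because alcohols can open the spiro enol lactone, removes F1. The route is rejoined at 17.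

Step 12. The cis relation may be eroded if the cyclopropane opens by ionisation at the benzylic carbon, or if free iodide exchanges with the benzylic iodide before the ring closes; closure through the lactone oxygen is a further leak. The fallback splits the two inversions into two separately controlled operations. Setting out from 17, one equivalent of anhydrous HBr (as its solution in acetic acid) in CH2Cl2 at −40 °C is added across the bond between the spiro carbon and the benzylic carbon, bromide entering at the benzylic carbon with inversion and the proton ending on the dione oxygen. This homoconjugate addition should give the benzylic bromide 4-[(1S,2R)-2-(4-acetoxy-2-oxo-2H-pyran-6-yl)-1-bromo-2-[6-(3,4-diacetoxyphenyl)-4-hydroxy-2-oxo-2H-pyran-3-yl]ethyl]-1,2-phenylene diacetate F2, which is isolated so that its configuration can be checked and no free halide remains. Treatment with i-Pr2NEt in MeCN at 0 °C then generates the pyronolate, which closes on the benzylic carbon through the C7a oxygen with the second inversion. The route is rejoined at 19.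

Step 6. Hydrogenation may run on to the saturated bridge or into the pyrone ring, or the Z-alkene may isomerise to E on the metal surface. The fallback replaces surface hydrogenation by hydroboration and protonolysis. Setting out from 9, dicyclohexylborane (1.05 equiv, THF, 0 °C) adds syn across the alkyne, boron going to the pyronyl-bearing carbon, to give the (Z)-alkenyl(dicyclohexyl)borane F3. Protonolysis of the C–B bond with acetic acid at rt proceeds with retention and cannot over-reduce. The route is rejoined at 10.

Further compounds
F1 | step 11 | (1S,2S,3R)-2-(4-acetoxy-2-oxo-2H-pyran-6-yl)-1,6-bis(3,4-diacetoxyphenyl)-5-oxaspiro[2.5]oct-6-ene-4,8-dione (enantiomer of 17) | O=c1cc(OC(C)=O)cc([C@@H]2[C@@]3(C(=O)C=C(c4ccc(OC(C)=O)c(OC(C)=O)c4)OC3=O)[C@@H]2c2ccc(OC(C)=O)c(OC(C)=O)c2)o1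
F2 | step 12 | 4-[(1S,2R)-2-(4-acetoxy-2-oxo-2H-pyran-6-yl)-1-bromo-2-[6-(3,4-diacetoxyphenyl)-4-hydroxy-2-oxo-2H-pyran-3-yl]ethyl]-1,2-phenylene diacetate | O=c1cc(OC(C)=O)cc([C@H]([C@H](Br)c2ccc(OC(C)=O)c(OC(C)=O)c2)c2c(O)cc(-c3ccc(OC(C)=O)c(OC(C)=O)c3)oc2=O)o1
F3 | step 6 | 4-[(Z)-2-(4-acetoxy-2-oxo-2H-pyran-6-yl)-2-(dicyclohexylboranyl)ethenyl]-1,2-phenylene diacetate | CC(=O)Oc1cc(/C(B(C2CCCCC2)C2CCCCC2)=C\c2ccc(OC(C)=O)c(OC(C)=O)c2)oc(=O)c1
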